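**Retrosynthetic overview**
1. Last disconnection: the 2,3-dimethoxy-1,4-benzoquinone ring is traced back to a four-membered ring, a 4-alkynyl-4-hydroxy-2,3-dimethoxycyclobut-2-enone. On heating this should isomerise to the quinone (Moore rearrangement, four-ring to six-ring) without reagent, oxidant or protecting group.
2. Enabling feature: the quinone edge C1(=O)-C2(OMe)=C3(OMe)-C4(=O) is the carbon ring of dimethyl squarate, and the pair C5(CH2-imidazolyl)=C6-H is an alkyne. C6-H takes the carbinol hydrogen, and the sp3 CH2 between quinone C5 and imidazole C5 makes the alkyne terminus alkyl-like, which directs closure to the six-ring.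
3. The cyclobutenone comes from dimethyl squarate and the N,C-dilithiated 5-propargyl analogue of the target (one C-C bond).
4. That alkyne comes from 2-amino-4-(4-methoxybenzyl)-1-methyl-5-propargylimidazole and 1-methylparabanic acid. The aminoimidazole comes from cyanamide and an α-(methylamino)ketone made from Boc-propargylglycine (N-methylation, Weinreb amide, 4-methoxybenzylmagnesium chloride).
5. Ring order: anisole ring bought; imidazole ring (step 4); imidazolidinetrione ring (made in step 5, joined in step 6); four-membered ring bought and attached (step 7); quinone ring last (step 8).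

Key step: step 8

Remark on the chemistry: the target has no stereocentre. The α-carbon of the amino acid is drawn with retention, although it may racemise, and it is erased when the imidazole forms. The carbinol carbon of the cyclobutenone forms as a racemate and is erased in the ring expansion. All amidine compounds are drawn in the exocyclic N-H tautomer of the given structure.

**Route**

Step 1
Reactants: 1 N-Boc-L-propargylglycine, (2S)-2-[(tert-butoxycarbonyl)amino]pent-4-ynoic acid
Product: 2 (2S)-2-[(tert-butoxycarbonyl)(methyl)amino]pent-4-ynoic acid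
Conditions: NaH (3 equiv), MeI (5 equiv), THF, 0 °C to rt; then H2O, aq HCl to pH 3
Reagents that add atoms: iodomethane CI
Why: N-alkylation of the sodium carbamate of a Boc amino acid (NaH/MeI N-methylation) should occur at nitrogen only, since the sodium carboxylate is not esterified in THF and NaH does not metalate the terminal alkyne at this temperature; the α-stereocentre is not involved.

Step 2
Reactants: 2 (2S)-2-[(tert-butoxycarbonyl)(methyl)amino]pent-4-ynoic acid
Product: 4 tert-butyl N-{(2S)-1-[methoxy(methyl)amino]-1-oxopent-4-yn-2-yl}-N-methylcarbamate (Weinreb amide), via acyl imidazolide 3 (not isolated)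
Conditions: CDI, CH2Cl2, 0 °C to rt; then MeNH(OMe)·HCl, rt
Reagents that add atoms: N,O-dimethylhydroxylamine hydrochloride CNOC.Cl; 1,1'-carbonyldiimidazole O=C(n1ccnc1)n1ccnc1 (imidazolyl group of 3 only; no atom stays in 4)
Why: Carbonyldiimidazole activation followed by aminolysis (Weinreb amide formation) is mild enough for the Boc group and the alkyne, and the released imidazole takes up the HCl of the amine salt.

Step 3
Reactants: 4 Weinreb amide; 5 4-methoxybenzylmagnesium chloride (commercial THF solution)
Product: 6 tert-butyl N-[(3S)-1-(4-methoxyphenyl)-2-oxohex-5-yn-3-yl]-N-methylcarbamate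
Conditions: 5 (3 equiv), THF, −20 to 0 °C; aq NH4Cl
Reagents that add atoms: none
Why: Weinreb ketone synthesis: chelation holds the adduct until the quench so the benzylic Grignard reagent adds only once, the extra reagent covers the alkyne C-H (which returns on quench), and the carbamate is inert at this temperature.

Step 4
Reactants: 6 tert-butyl N-[(3S)-1-(4-methoxyphenyl)-2-oxohex-5-yn-3-yl]-N-methylcarbamate
Product: 9 2-amino-4-(4-methoxybenzyl)-1-methyl-5-(prop-2-ynyl)-1H-imidazole, via aminoketone hydrochloride 7 (not isolated), via ketoguanidine 8 (not isolated)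
Conditions: 4 M HCl in 1,4-dioxane, rt, evaporate; H2NCN, H2O-EtOH, pH 4.5 (aq NaOH), 95 °C; basify (aq NaOH)
Reagents that add atoms: cyanamide N#CN; hydrogen chloride Cl (chloride of 7 only; no atom stays in 9)
Why: Acidolysis of the Boc group and Marckwald-type cyclocondensation of the α-aminoketone salt with cyanamide: the methylamino nitrogen adds to the nitrile, the NH2 group of 8 condenses with the ketone (5-exo-trig) and loss of water aromatises the ring, which places N-methyl next to the propargyl-bearing carbon and erases the stereocentre, while pH 4.5 suppresses self-condensation of the aminoketone.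

Step 5
Reactants: 10 N-methylurea
Product: 11 1-methylimidazolidine-2,4,5-trione (1-methylparabanic acid)
Conditions: (COCl)2, THF, 0 °C to reflux
Reagents that add atoms: oxalyl chloride O=C(Cl)C(=O)Cl
Why: Double N-acylation of the urea by oxalyl chloride (classical parabanic acid synthesis) closes the five-membered trione ring with loss of HCl.

Step 6
Reactants: 9 2-amino-4-(4-methoxybenzyl)-1-methyl-5-(prop-2-ynyl)-1H-imidazole; 11 1-methylparabanic acid
Product: 13 4-{[4-(4-methoxybenzyl)-1-methyl-5-(prop-2-ynyl)-1H-imidazol-2-yl]amino}-1-methyl-1H-imidazole-2,5-dione, via O-silyl imidate 12 (not isolated)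
Conditions: 11, BSA, MeCN, 80 °C, evaporate; 9, toluene, 110 °C; aq work-up
Reagents that add atoms: N,O-bis(trimethylsilyl)acetamide CC(=N[Si](C)(C)C)O[Si](C)(C)C (silyl group of 12 only; no atom stays in 13)
Why: Silylation turns the only N-H lactam unit of 11 into the O-silyl imidate 12, and addition-elimination of the exocyclic amino group of 9 at that carbon, activated by the neighbouring carbonyl, gives the amidine (the established condensation of 2-aminoimidazoles with silylated 1-methylparabanic acid), with the alkyne as a spectator.

Step 7
Reactants: 13 5-propargyl amidine; 14 dimethyl squarate (3,4-dimethoxycyclobut-3-ene-1,2-dione)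
Product: 16 racemic 4-hydroxy-2,3-dimethoxy-4-(3-{4-(4-methoxybenzyl)-1-methyl-2-[(1-methyl-2,5-dioxo-2,5-dihydro-1H-imidazol-4-yl)amino]-1H-imidazol-5-yl}prop-1-ynyl)cyclobut-2-en-1-one, via dilithio species 15 (not isolated)
Conditions: LiN(i-Pr)2 (2.1 equiv, commercial solution), THF, −78 °C; cannulate into 14 (1.3 equiv), THF, −78 °C; aq NH4Cl at −78 °C
Reagents that add atoms: lithium diisopropylamide [Li]N(C(C)C)C(C)C (lithium of 15 only; no atom stays in 16)
Why: 1,2-Addition of a lithium acetylide to one of the two equivalent carbonyl groups of dimethyl squarate (the standard entry to 4-alkynyl-4-hydroxycyclobutenones): the first equivalent of base removes the acidic amidine N-H, whose delocalised anion shields the dione ring from nucleophiles, the second removes the alkyne C-H, and the new carbinol stereocentre forms as a racemate, which does not matter because step 8 erases it.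

Step 8
Reactants: 16 4-alkynyl-4-hydroxy-2,3-dimethoxycyclobutenone
Product: 19 naamidine F, via enynylketene 17 (not isolated), via aryl-phenoxyl diradical 18 (not isolated)
Conditions: PhCl (0.01 M, degassed, Ar), 132 °C (reflux)
Reagents that add atoms: none
Why: Heating opens the four-membered ring of 16 by a conrotatory 4π electrocyclic reaction in which the donor hydroxyl turns outward, so that the alkynyl group of enynylketene 17 lies cis to the ketene carbon. The ketene carbon (the future quinone C4) then bonds to the distal alkyne carbon in a Moore cyclisation, the ketene counterpart of the Myers-Saito cycloaromatisation; this 6-endo-dig closure takes both alkyne carbons into the ring, enlarges the four-ring by two atoms and gives the aryl σ/phenoxyl diradical 18. Transfer of the hydroxyl hydrogen to the aryl radical centre delivers quinone 19 at its final oxidation level without any oxidant, which is the Moore rearrangement of 4-alkynyl-4-hydroxycyclobutenones, with close precedent for 2,3-dimethoxy members bearing alkyl-substituted alkynes. No stereocentre is formed and the racemic carbinol centre of 16 is erased. The selectivity needed is six-ring against five-ring closure (5-exo-dig, leading to an alkylidenecyclopentenedione), and it is secured by the sp3 CH2 at the alkyne terminus, which gives no stabilisation to an exocyclic vinyl radical, while the substitution pattern (CH2-imidazolyl next to one carbonyl, H next to the other, both methoxy groups opposite) is fixed by connectivity. High dilution and the weakly nucleophilic, hydrogen-bonded amidine N-H should keep the ketene from being trapped before it cyclises.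

**Compound list**
1 | N-Boc-L-propargylglycine | C#CC[C@H](NC(=O)OC(C)(C)C)C(=O)O | starting material
2 | (2S)-2-[(tert-butoxycarbonyl)(methyl)amino]pent-4-ynoic acid | C#CC[C@H](N(C)C(=O)OC(C)(C)C)C(=O)O | intermediate
3 | acyl imidazolide of 2 (not isolated) | C#CC[C@H](N(C)C(=O)OC(C)(C)C)C(=O)n1ccnc1 | intermediate
4 | Weinreb amide of 2 | C#CC[C@H](N(C)C(=O)OC(C)(C)C)C(=O)N(C)OC | intermediate
5 | 4-methoxybenzylmagnesium chloride | COc1ccc(C[Mg]Cl)cc1 | starting material
6 | tert-butyl N-[(3S)-1-(4-methoxyphenyl)-2-oxohex-5-yn-3-yl]-N-methylcarbamate | C#CC[C@H](N(C)C(=O)OC(C)(C)C)C(=O)Cc1ccc(OC)cc1 | intermediate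
7 | (3S)-1-(4-methoxyphenyl)-3-(methylamino)hex-5-yn-2-one hydrochloride (not isolated) | C#CC[C@H](NC)C(=O)Cc1ccc(OC)cc1.Cl | intermediate
8 | 1-[(3S)-1-(4-methoxyphenyl)-2-oxohex-5-yn-3-yl]-1-methylguanidine (not isolated) | C#CC[C@H](N(C)C(N)=N)C(=O)Cc1ccc(OC)cc1 | intermediate
9 | 2-amino-4-(4-methoxybenzyl)-1-methyl-5-(prop-2-ynyl)-1H-imidazole | C#CCc1c(Cc2ccc(OC)cc2)nc(N)n1C | intermediate
10 | N-methylurea | CNC(N)=O | starting material
11 | 1-methylimidazolidine-2,4,5-trione | CN1C(=O)NC(=O)C1=O | intermediate
12 | 1-methyl-4-(trimethylsilyloxy)-1H-imidazole-2,5-dione (not isolated) | CN1C(=O)N=C(O[Si](C)(C)C)C1=O | intermediate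
13 | 4-{[4-(4-methoxybenzyl)-1-methyl-5-(prop-2-ynyl)-1H-imidazol-2-yl]amino}-1-methyl-1H-imidazole-2,5-dione | C#CCc1c(Cc2ccc(OC)cc2)nc(NC2=NC(=O)N(C)C2=O)n1C | intermediate
14 | dimethyl squarate | COC1=C(OC)C(=O)C1=O | starting material
15 | N,C-dilithio derivative of 13 (not isolated) | [Li]C#CCc1c(Cc2ccc(OC)cc2)nc(N([Li])C2=NC(=O)N(C)C2=O)n1C | intermediate
16 | racemic 4-alkynyl-4-hydroxy-2,3-dimethoxycyclobut-2-en-1-one (full name in step 7) | COC1=C(OC)C(O)(C#CCc2c(Cc3ccc(OC)cc3)nc(NC3=NC(=O)N(C)C3=O)n2C)C1=O | intermediate
17 | (Z)-enynylketene, alkynyl cis to the ketene-bearing carbon (not isolated) | COC(=C=O)/C(OC)=C(/O)C#CCc1c(Cc2ccc(OC)cc2)nc(NC2=NC(=O)N(C)C2=O)n1C | intermediate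
18 | aryl σ/phenoxyl diradical (not isolated) | COc1c(OC)c(O)[c]c(Cc2c(Cc3ccc(OC)cc3)nc(NC3=NC(=O)N(C)C3=O)n2C)c1[O] | intermediate
19 | naamidine F | COC1=C(OC)C(=O)C(Cc2c(Cc3ccc(OC)cc3)nc(NC3=NC(=O)N(C)C3=O)n2C)=CC1=O | target

**Step count**
- Total step count: 8.
- Longest linear sequence: 7 (steps 1, 2, 3, 4, 6, 7, 8). Step 5 is a one-step side branch.

**Steps most likely to fail**

Step 7.
- What may go wrong:
  - Metalation may be incomplete or misdirected, with proton loss from the propargylic CH2 and drift towards the allene.
  - The dilithio species may precipitate.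
  - The carbanion or the nitrogen anion may attack the wrong electrophilic site, either the dione ring or the methoxy-bearing carbons of the squarate.
- Fallback: the order of events is changed so that the acetylide is made on a substrate without an acidic N-H and without the dione ring. It sets out from 9 and rejoins the route at 19.
  - Compound 9 would be treated with Boc2O, Et3N and DMAP in CH2Cl2 to give the N,N-di-Boc aminoimidazole F1.
  - n-BuLi (1 equiv, THF, −78 °C) followed by 14 would give the di-Boc alkynylcyclobutenone F2.
  - Heating in chlorobenzene as in step 8 would give the di-Boc quinone F3 by the same four-to-six ring expansion.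
  - CF3CO2H in CH2Cl2 would release the 2-aminoimidazole quinone F4, kept as its trifluoroacetate until use.
  - Condensation with 12 (from 11 and BSA, toluene, heat) would lead to 19.

Step 8.
- What may go wrong:
  - The aryl radical centre may be intercepted by 1,6-hydrogen transfer from the N-methyl group or the diarylmethane-type CH2, followed by radical recombination.
  - Five-ring closure may compete.
  - The ketene may be captured by an N-H group before it cyclises.
- Fallback: the diradical pathway is replaced by a closed-shell pericyclic one that still enlarges the four-ring to the six-ring. It sets out from 16 and rejoins at 19.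
  - Semihydrogenation of 16 (H2, Pd/CaCO3 poisoned with Pb(OAc)2, quinoline, EtOAc) would give the (Z)-alkenylcyclobutenone F5.
  - Heating in toluene at 110 °C would bring about 4π opening, 6π electrocyclisation of the dienylketene and tautomerisation to the hydroquinone F6.
  - Ag2O in CH2Cl2 would oxidise it to 19.

Step 6.
- What may go wrong:
  - The condensation may be sluggish.
  - The ring nitrogen may react in place of the exocyclic amino group.
  - The alkyne may slowly isomerise to the allene during long heating with a basic aminoimidazole.
- Fallback: the dione ring is built stepwise on the amine near room temperature instead of joining a preformed ring. It sets out from 9 and rejoins at 13.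
  - Compound 9 and ethyl 2-ethoxy-2-iminoacetate (EtOH, rt) would give the amidine ester F7.
  - Methyl isocyanate and Et3N in THF (rt to 50 °C) would carbamoylate the free amidine nitrogen.
  - The resulting N-methylurea nitrogen would then close onto the ester with loss of ethanol to give 13.

**Further compounds**
F1 | step 7 | di-tert-butyl N-[4-(4-methoxybenzyl)-1-methyl-5-(prop-2-ynyl)-1H-imidazol-2-yl]imidodicarbonate | C#CCc1c(Cc2ccc(OC)cc2)nc(N(C(=O)OC(C)(C)C)C(=O)OC(C)(C)C)n1C
F2 | step 7 | racemic di-Boc 4-alkynyl-4-hydroxy-2,3-dimethoxycyclobut-2-en-1-one | COC1=C(OC)C(O)(C#CCc2c(Cc3ccc(OC)cc3)nc(N(C(=O)OC(C)(C)C)C(=O)OC(C)(C)C)n2C)C1=O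
F3 | step 7 | di-Boc 2-aminoimidazolylmethyl-2,3-dimethoxy-1,4-benzoquinone | COC1=C(OC)C(=O)C(Cc2c(Cc3ccc(OC)cc3)nc(N(C(=O)OC(C)(C)C)C(=O)OC(C)(C)C)n2C)=CC1=O
F4 | step 7 | 5-{[2-amino-4-(4-methoxybenzyl)-1-methyl-1H-imidazol-5-yl]methyl}-2,3-dimethoxy-1,4-benzoquinone | COC1=C(OC)C(=O)C(Cc2c(Cc3ccc(OC)cc3)nc(N)n2C)=CC1=O
F5 | step 8 | racemic (Z)-4-alkenyl-4-hydroxy-2,3-dimethoxycyclobut-2-en-1-one | COC1=C(OC)C(O)(/C=C\Cc2c(Cc3ccc(OC)cc3)nc(NC3=NC(=O)N(C)C3=O)n2C)C1=O
F6 | step 8 | hydroquinone of naamidine F | COc1c(OC)c(O)c(Cc2c(Cc3ccc(OC)cc3)nc(NC3=NC(=O)N(C)C3=O)n2C)cc1O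
F7 | step 6 | ethyl 2-imino-2-{[4-(4-methoxybenzyl)-1-methyl-5-(prop-2-ynyl)-1H-imidazol-2-yl]amino}acetate | CCOC(=O)C(=N)Nc1nc(Cc2ccc(OC)cc2)c(CC#C)n1C
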